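**Retrosynthetic overview**
1. Feature: ring A is a 4-methoxyphenol (C5–OMe para to C8–OH, C6–H and C7–H between them) fused through C4a–C8a to quinone ring B. A methoxycarbene carbon (C5), a two-carbon alkyne (C6–C7) and one carbonyl ligand (C8) assemble this pattern with the two oxygens already different.
2. Endgame: the C1'–O acyl bond is cut last (senecioic acid). The ring B quinone goes back to its C1/C4 dimethyl ether, with O8 held as acetate so that only ring B is oxidised.
3. Key disconnection: C5–C6, C7–C8 and C8–C8a of ring A, leading to the aryl(methoxy)carbene Cr(CO)5 complex 10 and Me3SiC≡CH 11, where silicon stands in for H on C7.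
4. Complex 10 comes from aryl bromide 6 (Br–Li exchange, Cr(CO)6, Me3OBF4; C4a–C5 bond). C1' is set as (S) by catalytic asymmetric allylboration of aldehyde 1, and the prenyl end is made by cross-metathesis.
5. Ring order: ring B is the benzene ring of 1 from the start, and ring A is the only ring built (step 5).

Key step: step 5

Assumption: naphthalene positions carry the target numbering throughout, and (S)-TRIP phosphoric acid is taken to deliver allyl to the Si face of 1, as its sense with simple benzaldehydes implies; were the sense opposite, the (R)-acid would be used.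

**Step 1**
Reactants: 1 4-bromo-2,5-dimethoxybenzaldehyde; 2 allylboronic acid pinacol ester
Product: 4 (S)-1-(4-bromo-2,5-dimethoxyphenyl)but-3-en-1-ol, via pinacol borate 3 (not isolated)
Conditions: (S)-TRIP phosphoric acid (5 mol %), toluene, −30 °C; then H2O
Reagents that add atoms: allylboronic acid pinacol ester 2, C=CCB1OC(C)(C)C(C)(C)O1
Why: In this chiral-phosphoric-acid-catalysed asymmetric allylboration the acid protonates a pinacol oxygen of 2 and holds the formyl C–H in a closed chair transition state, so allyl should reach the Si face and set C1' as (S); a prenylboronate is not used because it would add through its γ-carbon.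

**Step 2**
Reactants: 4 (S)-1-(4-bromo-2,5-dimethoxyphenyl)but-3-en-1-ol
Product: 5 (S)-[1-(4-bromo-2,5-dimethoxyphenyl)but-3-enyloxy](tert-butyl)dimethylsilane
Conditions: TBSCl, imidazole, DMF, 0 °C → rt
Reagents that add atoms: tert-butyldimethylsilyl chloride, CC(C)(C)[Si](C)(C)Cl
Why: Imidazole-promoted O-silylation runs without acid, so the electron-rich benzylic C1'–O bond is not ionised, and the silyl ether should withstand n-BuLi at −78 °C, carbene formation and the neutral annulation.

**Step 3**
Reactants: 5 (S)-[1-(4-bromo-2,5-dimethoxyphenyl)but-3-enyloxy](tert-butyl)dimethylsilane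
Product: 6 (S)-[1-(4-bromo-2,5-dimethoxyphenyl)-4-methylpent-3-enyloxy](tert-butyl)dimethylsilane
Conditions: 2-methylbut-2-ene (large excess), (H2IMes)(PCy3)Cl2Ru=CHPh (second-generation Grubbs catalyst, 3 mol %), CH2Cl2, 35 °C, sealed tube
Reagents that add atoms: 2-methylbut-2-ene, CC=C(C)C
Why: Olefin cross-metathesis of a terminal alkene with excess 2-methylbut-2-ene transfers an isopropylidene unit and releases propene, a known allyl-to-prenyl conversion whose trisubstituted product re-enters the cycle only slowly and which does not touch C1'.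

**Step 4**
Reactants: 6 (S)-[1-(4-bromo-2,5-dimethoxyphenyl)-4-methylpent-3-enyloxy](tert-butyl)dimethylsilane; 7 hexacarbonylchromium Cr(CO)6
Product: 10 pentacarbonyl{methoxy[2,5-dimethoxy-4-((S)-1-(tert-butyldimethylsilyloxy)-4-methylpent-3-enyl)phenyl]carbene}chromium, via aryllithium 8 (not isolated), via lithium acylchromate 9 (not isolated)
Conditions: n-BuLi, Et2O, −78 °C; Cr(CO)6, −78 °C → rt; solvent removed; Me3OBF4, CH2Cl2, 0 °C → rt
Reagents that add atoms: hexacarbonylchromium 7, O=C=[Cr](=C=O)(=C=O)(=C=O)(=C=O)=C=O; trimethyloxonium tetrafluoroborate, C[O+](C)C.F[B-](F)(F)F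
Why: In this Fischer carbene synthesis, fast Br–Li exchange gives 8, which adds to a carbonyl ligand of Cr(CO)6 (forming C4a–C5) to give acylate 9, and the hard oxonium salt alkylates its oxygen to fix the methoxycarbene; the lithiated carbon lies para to the side chain, so no silyl migration is possible.

**Step 5**
Reactants: 10 pentacarbonyl{methoxy[2,5-dimethoxy-4-((S)-1-(tert-butyldimethylsilyloxy)-4-methylpent-3-enyl)phenyl]carbene}chromium; 11 trimethylsilylacetylene
Product: 13 2-[(S)-1-(tert-butyldimethylsilyloxy)-4-methylpent-3-enyl]-1,4,5-trimethoxy-7-(trimethylsilyl)naphthalen-8-ol, via tricarbonylchromium naphthol complex 12 (not isolated)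
Conditions: Me3SiC≡CH (2 equiv), THF (0.2 M, degassed), 50 °C, Ar; then air, Et2O, rt, filtration through silica
Reagents that add atoms: trimethylsilylacetylene 11, C#C[Si](C)(C)C
Why: Thermal loss of one cis carbonyl from 10 (eased by the ortho methoxyl, which can occupy the vacant site) lets 11 bind and insert into the Cr=C bond (C5–C6), carbonyl migration to the new vinylcarbene carbon gives a chromium-bound vinylketene (C7–C8), and closure onto C8a followed by tautomerisation gives the naphthol, first as its Cr(CO)3 complex 12 and then free after exposure to air. The closest known reaction type is the Dötz benzannulation of (2,5-dimethoxyphenyl)(methoxy)carbene Cr(CO)5 complexes with alkynes, in which Me3SiC≡CH is an established stand-in for acetylene, which itself performs poorly. Ring A, the only ring formed, closes by a six-electron electrocyclisation of the aryl vinylketene (C8–C8a), overall a [3+2+1] assembly. No stereocentre is created, and C1', which sits para to the carbene carbon under a silyl ether inert to neutral THF at 50 °C, keeps its (S) configuration. Closure can occur only at C8a because the other ortho carbon (C4) bears a methoxyl, O5 comes methylated from the carbene and O8 free from the carbonyl ligand, and the bulky silyl group should lie next to the carbonyl-derived C8 (on C7), an orientation that does not matter because silicon is removed next. Chromium, an ether solvent and a fairly high concentration favour the phenol channel over closure without carbonyl insertion, and decomplexation uses air alone because any cerium or iron oxidant would take the 4-methoxynaphthol of ring A to the wrong quinone.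

**Step 6**
Reactants: 13 2-[(S)-1-(tert-butyldimethylsilyloxy)-4-methylpent-3-enyl]-1,4,5-trimethoxy-7-(trimethylsilyl)naphthalen-8-ol
Product: 14 2-[(S)-1-hydroxy-4-methylpent-3-enyl]-1,4,5-trimethoxynaphthalen-8-ol
Conditions: Bu4NF·3H2O (5 equiv), THF (degassed), rt → 50 °C, Ar; pH 7 buffer
Reagents that add atoms: none
Why: In this fluoride-induced desilylation, fluoride cuts the O–Si bond at C1' and also the C7–Si bond (protodesilylation), because C7 lies ortho to the naphtholate oxygen and is easily protonated (its keto tautomer is an α-silyl ketone); the usual CF3CO2H is avoided because the C1'–O bond, benzylic to a trimethoxynaphthol, would ionise and cost the stereocentre and the prenyl alkene.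

**Step 7**
Reactants: 14 2-[(S)-1-hydroxy-4-methylpent-3-enyl]-1,4,5-trimethoxynaphthalen-8-ol
Product: 15 2-[(S)-1-hydroxy-4-methylpent-3-enyl]-1,4,5-trimethoxynaphthalen-8-yl acetate
Conditions: Ac2O (1.05 equiv), K2CO3 (1.5 equiv), acetone (degassed), 0 °C, Ar
Reagents that add atoms: acetic anhydride, CC(=O)OC(C)=O
Why: In this chemoselective phenolate acylation of the Schotten–Baumann type, carbonate deprotonates only the naphthol, and without an acyl-transfer catalyst the naphtholate outruns the neutral secondary alcohol for one equivalent of anhydride; the acetate then blocks ring A from reaching the quinone level in step 8.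

**Step 8**
Reactants: 15 2-[(S)-1-hydroxy-4-methylpent-3-enyl]-1,4,5-trimethoxynaphthalen-8-yl acetate
Product: 16 8-acetoxy-2-[(S)-1-hydroxy-4-methylpent-3-enyl]-5-methoxynaphthalene-1,4-dione
Conditions: (NH4)2Ce(NO3)6 (2.2 equiv), MeCN–H2O, 0 °C, short contact time
Reagents that add atoms: water, O
Why: In this oxidative demethylation of a 1,4-dimethoxyarene by tetravalent cerium, two one-electron oxidations with attack of water at C1 and C4 expel two methanols; ring B (two methoxyls and an alkyl group) is the richer ring and acylated O8 keeps ring A out, free 1-hydroxyalkyl and prenyl groups are known to survive this reagent on polymethoxynaphthalenes, and the cold, brief exposure limits ionisation at C1'.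

**Step 9**
Reactants: 16 8-acetoxy-2-[(S)-1-hydroxy-4-methylpent-3-enyl]-5-methoxynaphthalene-1,4-dione
Product: 17 8-hydroxy-2-[(S)-1-hydroxy-4-methylpent-3-enyl]-5-methoxynaphthalene-1,4-dione
Conditions: K2CO3 (0.2 equiv), MeOH, 0 °C; pH 5 buffer
Reagents that add atoms: none
Why: In this base-catalysed transesterification of the Zemplén type, the aryl acetate peri to the C1 carbonyl is an activated ester with a good phenolate leaving group; the step precedes acylation of C1' because a carboxylate at C1' of a quinone is prone to displacement in basic methanol, whereas the free carbinol offers no leaving group.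

**Step 10**
Reactants: 17 8-hydroxy-2-[(S)-1-hydroxy-4-methylpent-3-enyl]-5-methoxynaphthalene-1,4-dione; 18 3-methylbut-2-enoic acid (senecioic acid)
Product: 20 (S)-1-(8-hydroxy-5-methoxy-1,4-dioxo-1,4-dihydronaphthalen-2-yl)-4-methylpent-3-enyl 3-methylbut-2-enoate (target), via O-acylisourea 19 (not isolated)
Conditions: DCC (1.3 equiv), DMAP (0.1 equiv), CH2Cl2, 0 °C → rt
Reagents that add atoms: 3-methylbut-2-enoic acid 18, CC(C)=CC(=O)O
Why: In this Steglich esterification DMAP relays the acyl group of 19 to the secondary alcohol, while C8–OH, locked in a hydrogen bond to the C1 carbonyl, is a poor nucleophile (a selectivity known for side-chain acylation of peri-hydroxynaphthoquinone carbinols); the C1'–O bond is not broken, so (S) is retained, and carbodiimide activation avoids the base-induced deconjugation seen with senecioyl chloride.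

**Compound list**
1 | 4-bromo-2,5-dimethoxybenzaldehyde | COc1cc(Br)c(OC)cc1C=O | starting material
2 | allylboronic acid pinacol ester | C=CCB1OC(C)(C)C(C)(C)O1 | starting material
3 | (S)-2-[1-(4-bromo-2,5-dimethoxyphenyl)but-3-enyloxy]-4,4,5,5-tetramethyl-1,3,2-dioxaborolane (not isolated) | COc1cc(Br)c(OC)cc1[C@H](CC=C)OB1OC(C)(C)C(C)(C)O1 | intermediate
4 | (S)-1-(4-bromo-2,5-dimethoxyphenyl)but-3-en-1-ol | COc1cc(Br)c(OC)cc1[C@H](CC=C)O | intermediate
5 | (S)-[1-(4-bromo-2,5-dimethoxyphenyl)but-3-enyloxy](tert-butyl)dimethylsilane | COc1cc(Br)c(OC)cc1[C@H](CC=C)O[Si](C)(C)C(C)(C)C | intermediate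
6 | (S)-[1-(4-bromo-2,5-dimethoxyphenyl)-4-methylpent-3-enyloxy](tert-butyl)dimethylsilane | COc1cc(Br)c(OC)cc1[C@H](CC=C(C)C)O[Si](C)(C)C(C)(C)C | intermediate
7 | hexacarbonylchromium Cr(CO)6 | O=C=[Cr](=C=O)(=C=O)(=C=O)(=C=O)=C=O | starting material
8 | {2,5-dimethoxy-4-[(S)-1-(tert-butyldimethylsilyloxy)-4-methylpent-3-enyl]phenyl}lithium (not isolated) | [Li]c1cc(OC)c([C@H](CC=C(C)C)O[Si](C)(C)C(C)(C)C)cc1OC | intermediate
9 | lithium pentacarbonyl(aroyl)chromate from 8 and Cr(CO)6 (not isolated) | [Li+].[O-]C(=[Cr](=C=O)(=C=O)(=C=O)(=C=O)=C=O)c1cc(OC)c([C@H](CC=C(C)C)O[Si](C)(C)C(C)(C)C)cc1OC | intermediate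
10 | pentacarbonyl{methoxy[2,5-dimethoxy-4-((S)-1-(tert-butyldimethylsilyloxy)-4-methylpent-3-enyl)phenyl]carbene}chromium | COC(=[Cr](=C=O)(=C=O)(=C=O)(=C=O)=C=O)c1cc(OC)c([C@H](CC=C(C)C)O[Si](C)(C)C(C)(C)C)cc1OC | intermediate
11 | trimethylsilylacetylene | C#C[Si](C)(C)C | starting material
12 | Cr(CO)3 complex of naphthol 13, metal η6-bound to ring A, the η6 bond written as a dot (not isolated) | COc1cc([Si](C)(C)C)c(O)c2c(OC)c([C@H](CC=C(C)C)O[Si](C)(C)C(C)(C)C)cc(OC)c12.O=C=[Cr](=C=O)=C=O | intermediate
13 | 2-[(S)-1-(tert-butyldimethylsilyloxy)-4-methylpent-3-enyl]-1,4,5-trimethoxy-7-(trimethylsilyl)naphthalen-8-ol | COc1cc([Si](C)(C)C)c(O)c2c(OC)c([C@H](CC=C(C)C)O[Si](C)(C)C(C)(C)C)cc(OC)c12 | intermediate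
14 | 2-[(S)-1-hydroxy-4-methylpent-3-enyl]-1,4,5-trimethoxynaphthalen-8-ol | COc1ccc(O)c2c(OC)c([C@H](CC=C(C)C)O)cc(OC)c12 | intermediate
15 | 2-[(S)-1-hydroxy-4-methylpent-3-enyl]-1,4,5-trimethoxynaphthalen-8-yl acetate | COc1ccc(OC(C)=O)c2c(OC)c([C@H](CC=C(C)C)O)cc(OC)c12 | intermediate
16 | 8-acetoxy-2-[(S)-1-hydroxy-4-methylpent-3-enyl]-5-methoxynaphthalene-1,4-dione | COc1ccc(OC(C)=O)c2c1C(=O)C=C([C@H](CC=C(C)C)O)C2=O | intermediate
17 | 8-hydroxy-2-[(S)-1-hydroxy-4-methylpent-3-enyl]-5-methoxynaphthalene-1,4-dione | COc1ccc(O)c2c1C(=O)C=C([C@H](CC=C(C)C)O)C2=O | intermediate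
18 | 3-methylbut-2-enoic acid (senecioic acid) | CC(C)=CC(=O)O | starting material
19 | N,N'-dicyclohexyl-O-(3-methylbut-2-enoyl)isourea (not isolated) | CC(C)=CC(=O)OC(=NC1CCCCC1)NC1CCCCC1 | intermediate
20 | (S)-1-(8-hydroxy-5-methoxy-1,4-dioxo-1,4-dihydronaphthalen-2-yl)-4-methylpent-3-enyl 3-methylbut-2-enoate | COc1ccc(O)c2c1C(=O)C=C([C@H](CC=C(C)C)OC(=O)C=C(C)C)C2=O | target

**Total step count:** 10. **Longest linear sequence:** 10 steps (1 → 20).

**Steps most likely to fail**

**Step 5 (key step).**
- What may go wrong: the silyl-stabilised vinylketene may stall before electrocyclisation. Closure may occur without carbonyl insertion to give a five-membered ring. The very electron-rich ring A may be over-oxidised during decomplexation.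
- Fallback: it sets out from bromide 6 and comes back at diol 14, building ring A by an aryne cycloaddition instead of at chromium.
- LDA in THF (−78 °C → rt) removes the proton flanked by Br and OMe, and loss of lithium bromide gives the 3,6-dimethoxyaryne F1 across C4a–C8a.
- 2-Methoxyfuran, present in excess, traps F1 in a Diels–Alder reaction to give the 5-methoxy-5,8-epoxy-5,8-dihydronaphthalene F2.
- The bridgehead ketal of F2 opens on silica or on a mildly acidic work-up, and aromatisation gives the 5-methoxy-8-naphthol silyl ether F3.
- Bu4NF at 0 °C then frees the carbinol to give 14.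
- Cost: both aryne carbons are flanked by a methoxyl, so little control over the furan orientation is expected, and the isomer with the ring A oxygens exchanged has to be separated.

**Step 6.**
- What may go wrong: the C7–Si bond of an electron-rich ring may cleave incompletely while only the O–Si bond is cut, and the naphtholate may be oxidised by air on warming.
- Fallback: it sets out from carbene complex 10 and comes back at diol 14, with tin replacing silicon as the placeholder.
- Annulation of 10 with ethynyltributylstannane, followed by the same air work-up, should give the stannylnaphthol F4. Tin is expected on C6, next to the methoxy-bearing carbon, which is the contrasteric orientation known for stannylalkynes; its position does not matter.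
- The aryl–Sn bond of so rich a ring is cleaved by AcOH in THF at rt (protodestannylation), well below the acidity that endangers C1'–O. This gives the silyl ether F3 already described above.
- Bu4NF at 0 °C then has only the O–Si bond to cut and gives 14.

**Step 8.**
- What may go wrong: the free benzylic carbinol may be oxidised or its C–C bond cleaved. Acid-promoted ionisation at C1' may erode configuration before ring B is oxidised. Ring A may be attacked in competition.
- Fallback: it sets out from acetate 15 and comes back at target 20, with the carbinol esterified before the oxidation.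
- Steglich esterification of 15 with 18 (through 19) gives the aryl acetate senecioate F5.
- (NH4)2Ce(NO3)6 in MeCN–H2O at 0 °C oxidises ring B of F5 to the quinone acetate senecioate F6.
- A brief K2CO3-catalysed methanolysis at −20 °C removes only the activated aryl acetate and gives 20.
- Cost: the last step must then tell the aryl acetate from the C1' ester on a base-sensitive quinone.

**Further compounds**
F1 | step 5 | 3,6-dimethoxy-4-[(S)-1-(tert-butyldimethylsilyloxy)-4-methylpent-3-enyl]benzyne (transient) | COC1=C([C@H](CC=C(C)C)O[Si](C)(C)C(C)(C)C)C=C(OC)C#C1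
F2 | step 5 | 2-[(S)-1-(tert-butyldimethylsilyloxy)-4-methylpent-3-enyl]-1,4,5-trimethoxy-5,8-epoxy-5,8-dihydronaphthalene (bridgeheads unassigned) | COC12C=CC(O1)c1c(OC)c([C@H](CC=C(C)C)O[Si](C)(C)C(C)(C)C)cc(OC)c12
F3 | step 5 | 2-[(S)-1-(tert-butyldimethylsilyloxy)-4-methylpent-3-enyl]-1,4,5-trimethoxynaphthalen-8-ol | COc1ccc(O)c2c(OC)c([C@H](CC=C(C)C)O[Si](C)(C)C(C)(C)C)cc(OC)c12
F4 | step 6 | 2-[(S)-1-(tert-butyldimethylsilyloxy)-4-methylpent-3-enyl]-1,4,5-trimethoxy-6-(tributylstannyl)naphthalen-8-ol | COc1c([Sn](CCCC)(CCCC)CCCC)cc(O)c2c(OC)c([C@H](CC=C(C)C)O[Si](C)(C)C(C)(C)C)cc(OC)c12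
F5 | step 8 | (S)-1-(8-acetoxy-1,4,5-trimethoxynaphthalen-2-yl)-4-methylpent-3-enyl 3-methylbut-2-enoate | COc1ccc(OC(C)=O)c2c(OC)c([C@H](CC=C(C)C)OC(=O)C=C(C)C)cc(OC)c12
F6 | step 8 | (S)-1-(8-acetoxy-5-methoxy-1,4-dioxo-1,4-dihydronaphthalen-2-yl)-4-methylpent-3-enyl 3-methylbut-2-enoate | COc1ccc(OC(C)=O)c2c1C(=O)C=C([C@H](CC=C(C)C)OC(=O)C=C(C)C)C2=O
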